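**Retrosynthetic overview**
1. Target 27 ⇐ O-debenzylation of 26. Benzofuran C is made last, by Sonogashira/5-endo heteroannulation of propargyl spiroketal 19 with iodophenol 24.
2. Spiroketal 19 (ring B, spiro C–O bond, spiro centre) ⇐ new acid-catalysed dearomative 5-exo hydroalkoxylation of the 2-alkylbenzofuran in 18.
3. 18 ⇐ Ohira–Bestmann homologation of lactol 16 ⇐ enantioselective iminium Friedel–Crafts/hemiacetalisation of phenol 14 with benzofuranyl enal 13 (sets the benzylic CH).
4. 13 ⇐ benzofuran A from iodophenol 7 (Sonogashira/heteroannulation, oxidation, Wittig). All three arenes come from isovalerylphloroglucinol 3.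
5. Ring order: benzofuran A → temporary chromanol → spiro ring B closed onto ring A → benzofuran C.

Assumptions: reagents that deliver non-hydrogen atoms are numbered like starting materials. Lactol 16 is an anomeric mixture (hemiacetal carbon left undefined in its SMILES). In the descriptors, the spiro carbon is C2 and the substituted CH is C3; the target is (2R,3S) by my CIP analysis of the given SMILES.

**Step 1**
Reactants: 1 phloroglucinol; 2 3-methylbutanoyl chloride
Product: 3 1-(2,4,6-trihydroxyphenyl)-3-methylbutan-1-one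
Conditions: AlCl3 (3.5 equiv), PhNO2–CH2Cl2, 0 → 45 °C; then ice/1 M HCl
Reagents that add atoms: 3-methylbutanoyl chloride, CC(C)CC(Cl)=O
Why: Friedel–Crafts C-acylation of the electron-rich triol stops cleanly after one acyl group because the ketone deactivates the ring.

**Step 2**
Reactants: 3; 4 benzyl bromide
Product: 5 1-[2,4-bis(benzyloxy)-6-hydroxyphenyl]-3-methylbutan-1-one
Conditions: BnBr (2.2 equiv), K2CO3 (2.5 equiv), acetone, reflux
Reagents that add atoms: benzyl bromide, BrCc1ccccc1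
Why: Williamson etherification alkylates the two non-chelated phenols while the OH hydrogen-bonded to the ketone stays free.

**Step 3**
Reactants: 5; 6 benzyltrimethylammonium dichloroiodate
Product: 7 1-[4,6-bis(benzyloxy)-2-hydroxy-3-iodophenyl]-3-methylbutan-1-one
Conditions: BnMe3N·ICl2 (1.05 equiv), NaHCO3, CH2Cl2–MeOH, rt
Reagents that add atoms: benzyltrimethylammonium dichloroiodate, C[N+](C)(C)Cc1ccccc1.Cl[I-]Cl
Why: Electrophilic aromatic iodination goes ortho to the free phenol at C3 (between OH and OBn), which is less hindered than C5 between two OBn groups.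

**Step 4**
Reactants: 7; 8 prop-2-yn-1-ol
Product: 10 1-[4,6-bis(benzyloxy)-2-(hydroxymethyl)-1-benzofuran-7-yl]-3-methylbutan-1-one, via alkynylphenol 9 (not isolated)
Conditions: PdCl2(PPh3)2 (3 mol %), CuI (6 mol %), Et3N, DMF, 60 °C
Reagents that add atoms: prop-2-yn-1-ol, C#CCO
Why: Sonogashira coupling followed in the flask by 5-endo-dig cyclisation of the o-alkynylphenol (Castro–Stephens/Larock-type annulation) uses the only free OH, so the furan oxygen ends up ortho to the acyl group.

**Step 5**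
Reactants: 10
Product: 11 4,6-bis(benzyloxy)-7-(3-methylbutanoyl)-1-benzofuran-2-carbaldehyde
Conditions: activated MnO2 (15 equiv), CH2Cl2, rt
Reagents that add atoms: none
Why: MnO2 oxidation is selective for the heteroaryl (benzylic-type) carbinol and leaves the ketone and benzyl ethers untouched.

**Step 6**
Reactants: 11; 12 (triphenylphosphoranylidene)acetaldehyde
Product: 13 (2E)-3-[4,6-bis(benzyloxy)-7-(3-methylbutanoyl)-1-benzofuran-2-yl]prop-2-enal
Conditions: Ph3P=CHCHO (1.3 equiv), toluene, 80 °C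
Reagents that add atoms: (triphenylphosphoranylidene)acetaldehyde, O=CC=P(c1ccccc1)(c1ccccc1)c1ccccc1
Why: Wittig olefination with the stabilised formyl ylide is E-selective and reacts only with the aldehyde, not the hindered aryl ketone.

**Step 7**
Reactants: 3; 4 benzyl bromide
Product: 14 1-[4-(benzyloxy)-2,6-dihydroxyphenyl]-3-methylbutan-1-one
Conditions: BnBr (1.0 equiv), K2CO3 (1.05 equiv), DMF, 0 °C → rt
Reagents that add atoms: benzyl bromide, BrCc1ccccc1
Why: Mono-Williamson etherification goes to the para OH, the most acidic and only non-chelated phenol; over-alkylation gives 5, which is separable.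

**Step 8**
Reactants: 14; 13
Product: 16 1-[(4S)-5-(benzyloxy)-4-[4,6-bis(benzyloxy)-7-(3-methylbutanoyl)-1-benzofuran-2-yl]-2,7-dihydroxy-3,4-dihydro-2H-chromen-8-yl]-3-methylbutan-1-one (anomer mixture at C2), via open-chain aldehyde 15 (not isolated)
Conditions: (R)-α,α-diphenylprolinol TMS ether (20 mol %), PhCO2H (20 mol %), toluene, 0 °C → rt; 14 used in 1.5-fold excess
Reagents that add atoms: none
Why: Iminium-ion organocatalytic Friedel–Crafts alkylation/hemiacetalisation (Jørgensen–Hayashi catalyst), in which the CPh2OTMS group shields one face of the (E)-iminium so the symmetric phloroglucinol (both reactive carbons equivalent) adds to the Re face of Cβ to give the (S) benzylic centre, and the neighbouring OH traps the aldehyde as the lactol.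

**Step 9**
Reactants: 16; 17 dimethyl (1-diazo-2-oxopropyl)phosphonate
Product: 18 1-[4-(benzyloxy)-3-[(1S)-1-[4,6-bis(benzyloxy)-7-(3-methylbutanoyl)-1-benzofuran-2-yl]but-3-yn-1-yl]-2,6-dihydroxyphenyl]-3-methylbutan-1-one
Conditions: K2CO3 (3 equiv), MeOH–THF, 0 °C → rt
Reagents that add atoms: dimethyl (1-diazo-2-oxopropyl)phosphonate, CC(=O)C(=[N+]=[N-])P(=O)(OC)OC
Why: Ohira–Bestmann (Seyferth–Gilbert) homologation acts on the open aldehyde form of the lactol; the stereocentre is β to the carbonyl and cannot enolise, and the aryl ketones do not react under K2CO3/MeOH.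

**Step 10**
Reactants: 18
Product: 19 1,1'-[(2R,3S)-4,4',6'-tris(benzyloxy)-6-hydroxy-3-(prop-2-yn-1-yl)-3H,3'H-2,2'-spirobi[[1]benzofuran]-7,7'-diyl]bis(3-methylbutan-1-one)
Conditions: (S,S)-IDPi (confined imidodiphosphorimidate Brønsted acid, 5 mol %), 4 Å MS, CHCl3, 0 °C → rt
Reagents that add atoms: none
Why: Proposed new method: Brønsted-acid-catalysed dearomative intramolecular hydroalkoxylation of a benzofuran, in which the confined strong acid protonates C3 of the 2-alkylbenzofuran (whose furan ring adds almost no aromatic stabilisation beyond the benzene ring, so it behaves as an aryl enol ether), the resulting 3H-benzofuran-2-ylium/IDPi ion pair is captured 5-exo by the ortho phenol of ring B three atoms away (the ketone re-chelates with the remaining 6-OH, so no hydrogen bond is lost), and because ketal ionisation/re-closure is much faster than C-deprotonation the spiro centre settles, under control of the existing C3 centre, as the epimer with the propargyl group syn to the ring-A oxygen and anti to the ring-A CH2 (2R), while the confined anion suppresses bimolecular Friedel–Crafts attack on the cation; the closest known reaction types are chiral-phosphoric-acid/IDPi-catalysed spiroketalisation of cyclic enol ethers, IDPi-catalysed hydroalkoxylation of alkenes and halonium-triggered spiroketalisation of benzofurans.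

**Step 11**
Reactants: 3; 20 chloromethyl methyl ether
Product: 21 1-[2-hydroxy-4,6-bis(methoxymethoxy)phenyl]-3-methylbutan-1-one
Conditions: MOMCl (2.3 equiv), iPr2NEt (3 equiv), CH2Cl2, 0 °C → rt
Reagents that add atoms: chloromethyl methyl ether, COCCl
Why: O-alkylation (MOM protection) takes the two non-chelated phenols and leaves the ketone-chelated OH free.

**Step 12**
Reactants: 21; 6 benzyltrimethylammonium dichloroiodate
Product: 22 1-[2-hydroxy-3-iodo-4,6-bis(methoxymethoxy)phenyl]-3-methylbutan-1-one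
Conditions: BnMe3N·ICl2 (1.05 equiv), NaHCO3, CH2Cl2–MeOH, rt
Reagents that add atoms: benzyltrimethylammonium dichloroiodate, C[N+](C)(C)Cc1ccccc1.Cl[I-]Cl
Why: Electrophilic aromatic iodination ortho to the only free phenol, as in step 3, with the bicarbonate buffer protecting the MOM acetals.

**Step 13**
Reactants: 22; 4 benzyl bromide
Product: 23 1-[2-(benzyloxy)-3-iodo-4,6-bis(methoxymethoxy)phenyl]-3-methylbutan-1-one
Conditions: BnBr (1.5 equiv), K2CO3, Bu4NI (cat.), DMF, 60 °C
Reagents that add atoms: benzyl bromide, BrCc1ccccc1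
Why: Williamson etherification under forcing conditions caps the chelated phenol, which is the only remaining OH.

**Step 14**
Reactants: 23
Product: 24 1-[2-(benzyloxy)-4,6-dihydroxy-3-iodophenyl]-3-methylbutan-1-one
Conditions: 3 M HCl (cat.), MeOH, 45 °C
Reagents that add atoms: none
Why: Acid-catalysed acetal methanolysis removes both MOM groups while the benzyl ether and aryl iodide survive, leaving a free OH (para to the acyl group) next to iodine.

**Step 15**
Reactants: 19; 24
Product: 26 (2R,3S)-4,4',6'-tris(benzyloxy)-3-{[4-(benzyloxy)-6-hydroxy-5-(3-methylbutanoyl)-1-benzofuran-2-yl]methyl}-6-hydroxy-7,7'-bis(3-methylbutanoyl)-3H,3'H-2,2'-spirobi[[1]benzofuran], via alkynylphenol 25 (not isolated)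
Conditions: PdCl2(PPh3)2 (5 mol %), CuI (10 mol %), Et3N, DMF, 60 °C
Reagents that add atoms: none
Why: Sonogashira coupling/5-endo-dig heteroannulation, in which only the 4-OH of 24 is ortho to the new alkyne, so the furan oxygen of ring C ends up para to the acyl group; the basic conditions leave the spiroketal and both stereocentres untouched.

**Step 16**
Reactants: 26
Product: 27 (2R,3S)-3-{[4,6-dihydroxy-5-(3-methylbutanoyl)-1-benzofuran-2-yl]methyl}-4,4',6,6'-tetrahydroxy-7,7'-bis(3-methylbutanoyl)-3H,3'H-2,2'-spirobi[[1]benzofuran] (CNP0169640.1)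
Conditions: H2 (1 atm), 10 % Pd/C, EtOAc–MeOH, rt
Reagents that add atoms: none
Why: Pd-catalysed hydrogenolysis cleaves the four benzyl aryl ethers under neutral conditions that spare the non-benzylic spiroketal C–O bonds, the chelated aryl ketones and the 2-alkylbenzofuran, and touch no stereocentre.

**Compound list**
1 | phloroglucinol (benzene-1,3,5-triol) | Oc1cc(O)cc(O)c1 | starting material
2 | 3-methylbutanoyl chloride | CC(C)CC(Cl)=O | starting material
3 | 1-(2,4,6-trihydroxyphenyl)-3-methylbutan-1-one | CC(C)CC(=O)c1c(O)cc(O)cc1O | intermediate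
4 | benzyl bromide | BrCc1ccccc1 | starting material
5 | 1-[2,4-bis(benzyloxy)-6-hydroxyphenyl]-3-methylbutan-1-one | CC(C)CC(=O)c1c(O)cc(OCc2ccccc2)cc1OCc1ccccc1 | intermediate
6 | benzyltrimethylammonium dichloroiodate | C[N+](C)(C)Cc1ccccc1.Cl[I-]Cl | starting material
7 | 1-[4,6-bis(benzyloxy)-2-hydroxy-3-iodophenyl]-3-methylbutan-1-one | CC(C)CC(=O)c1c(O)c(I)c(OCc2ccccc2)cc1OCc1ccccc1 | intermediate
8 | prop-2-yn-1-ol | C#CCO | starting material
9 | 1-[4,6-bis(benzyloxy)-2-hydroxy-3-(3-hydroxyprop-1-yn-1-yl)phenyl]-3-methylbutan-1-one | CC(C)CC(=O)c1c(O)c(C#CCO)c(OCc2ccccc2)cc1OCc1ccccc1 | intermediate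
10 | 1-[4,6-bis(benzyloxy)-2-(hydroxymethyl)-1-benzofuran-7-yl]-3-methylbutan-1-one | CC(C)CC(=O)c1c(OCc2ccccc2)cc(OCc2ccccc2)c2cc(CO)oc12 | intermediate
11 | 4,6-bis(benzyloxy)-7-(3-methylbutanoyl)-1-benzofuran-2-carbaldehyde | CC(C)CC(=O)c1c(OCc2ccccc2)cc(OCc2ccccc2)c2cc(C=O)oc12 | intermediate
12 | (triphenylphosphoranylidene)acetaldehyde | O=CC=P(c1ccccc1)(c1ccccc1)c1ccccc1 | starting material
13 | (2E)-3-[4,6-bis(benzyloxy)-7-(3-methylbutanoyl)-1-benzofuran-2-yl]prop-2-enal | CC(C)CC(=O)c1c(OCc2ccccc2)cc(OCc2ccccc2)c2cc(/C=C/C=O)oc12 | intermediate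
14 | 1-[4-(benzyloxy)-2,6-dihydroxyphenyl]-3-methylbutan-1-one | CC(C)CC(=O)c1c(O)cc(OCc2ccccc2)cc1O | intermediate
15 | (3S)-3-[6-(benzyloxy)-2,4-dihydroxy-3-(3-methylbutanoyl)phenyl]-3-[4,6-bis(benzyloxy)-7-(3-methylbutanoyl)-1-benzofuran-2-yl]propanal | CC(C)CC(=O)c1c(O)cc(OCc2ccccc2)c(c1O)[C@H](CC=O)c1cc2c(OCc3ccccc3)cc(OCc3ccccc3)c(C(=O)CC(C)C)c2o1 | intermediate
16 | 1-[(4S)-5-(benzyloxy)-4-[4,6-bis(benzyloxy)-7-(3-methylbutanoyl)-1-benzofuran-2-yl]-2,7-dihydroxy-3,4-dihydro-2H-chromen-8-yl]-3-methylbutan-1-one (C2 anomer mixture) | CC(C)CC(=O)c1c(O)cc(OCc2ccccc2)c2c1OC(O)C[C@@H]2c1cc2c(OCc3ccccc3)cc(OCc3ccccc3)c(C(=O)CC(C)C)c2o1 | intermediate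
17 | dimethyl (1-diazo-2-oxopropyl)phosphonate | CC(=O)C(=[N+]=[N-])P(=O)(OC)OC | starting material
18 | 1-[4-(benzyloxy)-3-[(1S)-1-[4,6-bis(benzyloxy)-7-(3-methylbutanoyl)-1-benzofuran-2-yl]but-3-yn-1-yl]-2,6-dihydroxyphenyl]-3-methylbutan-1-one | CC(C)CC(=O)c1c(O)cc(OCc2ccccc2)c(c1O)[C@H](CC#C)c1cc2c(OCc3ccccc3)cc(OCc3ccccc3)c(C(=O)CC(C)C)c2o1 | intermediate
19 | 1,1'-[(2R,3S)-4,4',6'-tris(benzyloxy)-6-hydroxy-3-(prop-2-yn-1-yl)-3H,3'H-2,2'-spirobi[[1]benzofuran]-7,7'-diyl]bis(3-methylbutan-1-one) | CC(C)CC(=O)c1c(OCc3ccccc3)cc(OCc3ccccc3)c2c1O[C@]1(C2)Oc2c(C(=O)CC(C)C)c(O)cc(OCc3ccccc3)c2[C@@H]1CC#C | intermediate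
20 | chloromethyl methyl ether | COCCl | starting material
21 | 1-[2-hydroxy-4,6-bis(methoxymethoxy)phenyl]-3-methylbutan-1-one | CC(C)CC(=O)c1c(O)cc(OCOC)cc1OCOC | intermediate
22 | 1-[2-hydroxy-3-iodo-4,6-bis(methoxymethoxy)phenyl]-3-methylbutan-1-one | CC(C)CC(=O)c1c(O)c(I)c(OCOC)cc1OCOC | intermediate
23 | 1-[2-(benzyloxy)-3-iodo-4,6-bis(methoxymethoxy)phenyl]-3-methylbutan-1-one | CC(C)CC(=O)c1c(OCc2ccccc2)c(I)c(OCOC)cc1OCOC | intermediate
24 | 1-[2-(benzyloxy)-4,6-dihydroxy-3-iodophenyl]-3-methylbutan-1-one | CC(C)CC(=O)c1c(OCc2ccccc2)c(I)c(O)cc1O | intermediate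
25 | spiroketal 19 carrying a 2-(benzyloxy)-4,6-dihydroxy-3-(3-methylbutanoyl)phenyl group on the alkyne terminus | CC(C)CC(=O)c1c(OCc3ccccc3)cc(OCc3ccccc3)c2c1O[C@]1(C2)Oc2c(C(=O)CC(C)C)c(O)cc(OCc3ccccc3)c2[C@@H]1CC#Cc1c(O)cc(O)c(C(=O)CC(C)C)c1OCc1ccccc1 | intermediate
26 | (2R,3S)-4,4',6'-tris(benzyloxy)-3-{[4-(benzyloxy)-6-hydroxy-5-(3-methylbutanoyl)-1-benzofuran-2-yl]methyl}-6-hydroxy-7,7'-bis(3-methylbutanoyl)-3H,3'H-2,2'-spirobi[[1]benzofuran] | CC(C)CC(=O)c1c(OCc3ccccc3)cc(OCc3ccccc3)c2c1O[C@]1(C2)Oc2c(C(=O)CC(C)C)c(O)cc(OCc3ccccc3)c2[C@@H]1Cc1cc2c(OCc3ccccc3)c(C(=O)CC(C)C)c(O)cc2o1 | intermediate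
27 | (2R,3S)-3-{[4,6-dihydroxy-5-(3-methylbutanoyl)-1-benzofuran-2-yl]methyl}-4,4',6,6'-tetrahydroxy-7,7'-bis(3-methylbutanoyl)-3H,3'H-2,2'-spirobi[[1]benzofuran] (CNP0169640.1) | CC(C)CC(=O)c1c(O)cc(O)c2c1O[C@]1(C2)Oc2c(C(=O)CC(C)C)c(O)cc(O)c2[C@@H]1Cc1cc2c(O)c(C(=O)CC(C)C)c(O)cc2o1 | target

**Totals**
Total step count: 16. Longest linear sequence: 11 steps (1, 2, 3, 4, 5, 6, 8, 9, 10, 15, 16).

**Three steps most likely to fail**

Step 10 (proposed new dearomative spiroketalisation). The aryl ketal may not be sufficiently favoured over the benzofuran. The cation could also lose the C3 proton (epimerisation) or drift to the isomeric ring-B benzofuran on long exposure. The fallback uses known chemistry and sets out from 18. Halonium-triggered spiroketalisation of the benzofuran (NBS, CH2Cl2, −78 °C) closes ring B irreversibly under kinetic control and gives the bromo-spiroketal F4. Radical debromination (Bu3SnH added slowly, AIBN, benzene, 80 °C) removes the bromine before the alkyne can be hydrostannylated. The fallback comes back to the route at 19.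

Step 8 (asymmetric Friedel–Crafts/hemiacetalisation). The chelated, hindered phloroglucinol and the bulky β-benzofuranyl enal may give low rate or low ee, and the facial sense rests on the usual shielding model. The fallback sets out from 13 and 14 and abandons asymmetric catalysis. Pyrrolidine/benzoic acid (achiral iminium catalysis) gives the racemic lactol F1. Ohira–Bestmann homologation as in step 9 gives the racemic alkyne phenol F2. Preparative chiral SFC on an amylose phase separates the wanted enantiomer from the (R)-enantiomer F3, which is discarded. The fallback comes back to the route at 18.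

Step 15 (one-pot Sonogashira/heteroannulation). The iodide in 24 is electron-rich, flanked on both sides, and present as a phenoxide, so oxidative addition may be slow and alkyne homocoupling may win. The fallback sets out from 24 and separates coupling from ring closure. Selective acetylation of the non-chelated 4-OH (Ac2O, Et3N, CH2Cl2, 0 °C) gives the aryl acetate F5, a better oxidative-addition partner. Sonogashira coupling with 19 (Pd(PPh3)4, CuI, Et3N, THF, rt) gives the alkynyl aryl acetate F6. Methanolysis (K2CO3, MeOH) releases the alkynylphenol and the fallback comes back to the route at 25, now isolated. Gold catalysis (Ph3PAuNTf2, 2 mol %, CH2Cl2) then cyclises 25 to 26.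

**Further compounds**
F1 | step 8 | racemic 1-[5-(benzyloxy)-4-[4,6-bis(benzyloxy)-7-(3-methylbutanoyl)-1-benzofuran-2-yl]-2,7-dihydroxy-3,4-dihydro-2H-chromen-8-yl]-3-methylbutan-1-one (racemic lactol) | CC(C)CC(=O)c1c(O)cc(OCc2ccccc2)c2c1OC(O)CC2c1cc2c(OCc3ccccc3)cc(OCc3ccccc3)c(C(=O)CC(C)C)c2o1
F2 | step 8 | racemic 1-[4-(benzyloxy)-3-[1-[4,6-bis(benzyloxy)-7-(3-methylbutanoyl)-1-benzofuran-2-yl]but-3-yn-1-yl]-2,6-dihydroxyphenyl]-3-methylbutan-1-one (racemic alkyne phenol) | CC(C)CC(=O)c1c(O)cc(OCc2ccccc2)c(c1O)C(CC#C)c1cc2c(OCc3ccccc3)cc(OCc3ccccc3)c(C(=O)CC(C)C)c2o1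
F3 | step 8 | 1-[4-(benzyloxy)-3-[(1R)-1-[4,6-bis(benzyloxy)-7-(3-methylbutanoyl)-1-benzofuran-2-yl]but-3-yn-1-yl]-2,6-dihydroxyphenyl]-3-methylbutan-1-one (enantiomer of 18) | CC(C)CC(=O)c1c(O)cc(OCc2ccccc2)c(c1O)[C@@H](CC#C)c1cc2c(OCc3ccccc3)cc(OCc3ccccc3)c(C(=O)CC(C)C)c2o1
F4 | step 10 | 3'-bromo derivative of 19 (Br on the ring-A CH, trans to the newly formed C–O bond; same spiro and C3 configuration as 19) | CC(C)CC(=O)c1c(OCc3ccccc3)cc(OCc3ccccc3)c2c1O[C@]1([C@@H]2Br)Oc2c(C(=O)CC(C)C)c(O)cc(OCc3ccccc3)c2[C@@H]1CC#C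
F5 | step 15 | 3-(benzyloxy)-5-hydroxy-2-iodo-4-(3-methylbutanoyl)phenyl acetate | CC(C)CC(=O)c1c(OCc2ccccc2)c(I)c(OC(C)=O)cc1O
F6 | step 15 | 4-O-acetate of 25 (alkynyl aryl acetate) | CC(C)CC(=O)c1c(OCc3ccccc3)cc(OCc3ccccc3)c2c1O[C@]1(C2)Oc2c(C(=O)CC(C)C)c(O)cc(OCc3ccccc3)c2[C@@H]1CC#Cc1c(OC(C)=O)cc(O)c(C(=O)CC(C)C)c1OCc1ccccc1
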